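**Retrosynthetic overview**
1. Target 29 ← 28 (hydroxyl-directed hydrogenation sets C8) ← spiro ketone 23 (methylenation of C8, oxidation of C16, closure of the γ-lactone).
2. Key disconnection (retro-semipinacol): in ring B (C5–C6–C7–C8–C9–C10) the spiro ether carbon C9 lies between C8, which carries only H and CH3 and can therefore be a carbonyl, and the quaternary C10, while the C13 oxygen can reach C9 in a five-membered ring. Taking C9 out of ring B (C10 back onto C8) gives cyclopentanol 21 (ring C5–C6–C7–C8–C10) with a C9≡C11 alkyne and a free C13 hydroxyl.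
3. 21 ← enyne 20 (the C8 oxygen is put on last, on the open β face) ← enol triflate 13 + alkyne 19 (Sonogashira); 19 ← Sharpless epoxidation (C13).
4. 13 ← alkylation of the δ-lactone enolate, C3–C4 (ring A, C4) ← hydroxymethylation (C10, lactone) and Mukaiyama–Michael addition (C5) on (R)-4-silyloxycyclopentenone 1 (C6).
5. Order of ring formation: cyclopentene (from 1) → 19,20-δ-lactone → ring A → tetrahydrofuran together with ring B (ring expansion, step 16) → γ-butyrolactone.

Key step: step 16

Remark: labdane numbering is used throughout (C1–C10 ring carbons, C11–C16 side chain, C17 on C8, C18 and C19 on C4, C20 on C10; β is the face of C20); 7 is used as its E/Z mixture and 8–12 are mixtures at C4, which is without consequence because C4 is set in step 8.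

**Route**

Step 1
Reactants: 1 (R)-4-(tert-butyldimethylsilyloxy)cyclopent-2-en-1-one
Product: 2 (R)-2-iodo-4-(tert-butyldimethylsilyloxy)cyclopent-2-en-1-one
Conditions: I2, pyridine, CH2Cl2, 0 → 25 °C
Reagents that add atoms: iodine, [I][I]
Why: α-iodination of the enone by an addition–elimination sequence (pyridine adds in the conjugate sense, the enolate is iodinated, pyridine leaves); the C6 stereocentre is not touched.

Step 2
Reactants: 3 allyl chloride; 4 9-borabicyclo[3.3.1]nonane
Product: 5 9-(3-chloropropyl)-9-borabicyclo[3.3.1]nonane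
Conditions: THF, 0 → 25 °C, used as solution
Reagents that add atoms: none
Why: anti-Markovnikov hydroboration of the terminal alkene; the primary chloride is inert to the borane.

Step 3
Reactants: 2 (R)-2-iodo-4-(tert-butyldimethylsilyloxy)cyclopent-2-en-1-one; 5 9-(3-chloropropyl)-9-borabicyclo[3.3.1]nonane
Product: 6 (R)-2-(3-chloropropyl)-4-(tert-butyldimethylsilyloxy)cyclopent-2-en-1-one
Conditions: PdCl2(dppf) (3 mol %), AsPh3, Cs2CO3, DMF/THF/H2O, 25 °C
Reagents that add atoms: none
Why: B-alkyl Suzuki–Miyaura coupling of a 2-iodoenone brings in C1–C3 with the chloride as a latent leaving group; no stereocentre is touched.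

Step 4
Reactants: 6 (R)-2-(3-chloropropyl)-4-(tert-butyldimethylsilyloxy)cyclopent-2-en-1-one; 7 1-methoxy-1-(trimethylsilyloxy)prop-1-ene
Product: 8 Michael adduct as trimethylsilyl enol ether
Conditions: Ph3CClO4 (5 mol %), CH2Cl2, −78 °C
Reagents that add atoms: none
Why: Mukaiyama–Michael addition in which the ketene silyl acetal attacks C5 anti to the silyloxy group on C6 (sets C5) and the silyl group passes to the enolate oxygen, fixing the enol ether between C8 and C10.

Step 5
Reactants: 8 Michael adduct as trimethylsilyl enol ether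
Product: 10 trans-fused keto δ-lactone (chloride), via hydroxymethyl keto ester 9 (not isolated)
Conditions: HCHO (37 % aq.), Yb(OTf)3 (10 mol %), THF, 25 °C; then PPTS, toluene, 80 °C
Reagents that add atoms: formaldehyde, C=O
Why: Mukaiyama aldol hydroxymethylation in water: formaldehyde attacks C10 anti to the side chain on C5, so C20 ends cis to H5 and to the silyloxy group as in three-component cyclopentenone couplings (sets C10), and the hydroxy ester then closes to the trans-fused δ-lactone by acid-catalysed transesterification.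

Step 6
Reactants: 10 trans-fused keto δ-lactone (chloride)
Product: 11 bicyclic enol triflate (chloride)
Conditions: KN(SiMe3)2 (1.05 equiv), PhNTf2, THF, −78 °C
Reagents that add atoms: N-phenylbis(trifluoromethanesulfonimide), O=S(=O)(N(c1ccccc1)S(=O)(=O)C(F)(F)F)C(F)(F)F
Why: kinetic deprotonation at C7, the only enolisable position of the ketone, and O-triflation at −78 °C before the enolate can expel the β-silyloxy group; the less acidic lactone α-hydrogen is left by one equivalent of base.

Step 7
Reactants: 11 bicyclic enol triflate (chloride)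
Product: 12 bicyclic enol triflate (iodide)
Conditions: NaI, acetone, reflux
Reagents that add atoms: sodium iodide, [Na+].[I-]
Why: Finkelstein exchange gives the primary iodide needed for ring closure; the enol triflate and the lactone do not react with iodide.

Step 8
Reactants: 12 bicyclic enol triflate (iodide)
Product: 13 tricyclic enol triflate
Conditions: LiN(i-Pr)2 (1.3 equiv), THF/DMPU, −78 → 0 °C
Reagents that add atoms: none
Why: intramolecular C-alkylation of the δ-lactone enolate (6-exo-tet) closes ring A as a bicyclo[3.3.1]nonane; the chain on C10 can reach the planar C4 enolate carbon on one face only, so C4 is set with C19 in the bridge and C18 exo whatever the C4 configuration of 12.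

Step 9
Reactants: 14 4-(tert-butyldimethylsilyloxy)butanal
Product: 15 2-methylene-4-(tert-butyldimethylsilyloxy)butanal
Conditions: HCHO (37 % aq.), pyrrolidine (10 mol %), EtCO2H (10 mol %), i-PrOH, 45 °C
Reagents that add atoms: formaldehyde, C=O
Why: amine-catalysed α-methylenation of an aldehyde (Mannich condensation followed by elimination).

Step 10
Reactants: 15 2-methylene-4-(tert-butyldimethylsilyloxy)butanal
Product: 16 2-[2-(tert-butyldimethylsilyloxy)ethyl]prop-2-en-1-ol
Conditions: NaBH4, CeCl3·7H2O, MeOH, −40 °C
Reagents that add atoms: none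
Why: Luche 1,2-reduction of the enal.

Step 11
Reactants: 16 2-[2-(tert-butyldimethylsilyloxy)ethyl]prop-2-en-1-ol
Product: 17 (R)-epoxy alcohol
Conditions: Ti(OiPr)4 (10 mol %), D-(−)-diethyl tartrate (12 mol %), t-BuOOH, 4 Å molecular sieves, CH2Cl2, −20 °C
Reagents that add atoms: tert-butyl hydroperoxide, CC(C)(C)OO
Why: Sharpless asymmetric epoxidation of a 2-substituted allylic alcohol; the D-tartrate ligand selects the alkene face that gives the (R)-epoxide, which sets C13.

Step 12
Reactants: 17 (R)-epoxy alcohol
Product: 18 (S)-epoxide 4-methoxybenzyl ether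
Conditions: NaH, 4-MeOC6H4CH2Cl, Bu4NI (cat.), THF/DMF, 0 → 25 °C
Reagents that add atoms: 4-methoxybenzyl chloride, COc1ccc(CCl)cc1
Why: Williamson etherification of the primary alkoxide; the quaternary epoxide carbon is not attacked, so C13 keeps its configuration (the descriptor changes by priority only).

Step 13
Reactants: 18 (S)-epoxide 4-methoxybenzyl ether
Product: 19 (R)-alkynol
Conditions: LiC≡CH·H2NCH2CH2NH2, DMSO, 25 °C
Reagents that add atoms: lithium acetylide (ethylenediamine complex), [Li+].[C-]#C
Why: SN2 opening of the 2,2-disubstituted epoxide at its CH2 carbon (C12) by acetylide, which leaves the C13–O bond and its configuration untouched.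

Step 14
Reactants: 13 tricyclic enol triflate; 19 (R)-alkynol
Product: 20 tricyclic enyne
Conditions: Pd(PPh3)4 (5 mol %), CuI (10 mol %), i-Pr2NH, DMF, 25 °C
Reagents that add atoms: none
Why: Sonogashira coupling of the enol triflate with the terminal alkyne joins C8 to C9 while C8 stays planar; the free tertiary alcohol is tolerated.

Step 15
Reactants: 20 tricyclic enyne
Product: 21 tricyclic alkynediol (8β-hydroxy)
Conditions: Co(acac)2 (20 mol %), PhSiH3, O2 (1 atm), i-PrOH/CH2Cl2, 0 → 25 °C
Reagents that add atoms: dioxygen, O=O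
Why: Mukaiyama hydration: hydrogen atom transfer to C7 gives the tertiary propargylic C8 radical, which takes up O2 at C8 anti to the axial C1 methylene on C10, so the hydroxyl ends β and the alkyne α (sets C8 of 21); this is the epimer that acetylide addition to a C8 ketone, which would come in anti to the same methylene, would not give.

Step 16
Reactants: 21 tricyclic alkynediol (8β-hydroxy)
Product: 23 spiro ketone (ring B formed), via dihydrofuranyl carbinol 22 (not isolated)
Conditions: Ph3PAuNTf2 (5 mol %), TsOH·H2O (10 mol %), CH2Cl2, 0 → 25 °C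
Reagents that add atoms: none
Why: Proposed new method: the cationic gold catalyst activates the C9≡C11 alkyne for 5-endo-dig attack of the C13 hydroxyl (this closes the tetrahydrofuran), protodeauration gives dihydrofuran 22, and the sulfonic acid protonates C11 to the C9 oxocarbenium ion, to which the C8–C10 bond shifts while the C8 hydroxyl becomes the ketone; ring B is closed by this 1,2-alkyl shift, a one-carbon expansion of the cyclopentane, and not by a cyclisation. The closest known reactions are the gold/Brønsted acid tandem cycloisomerisation–hydroalkoxylation of homopropargylic alcohols, which makes such oxocarbenium ions from alkynols, and the oxonium-ion-initiated pinacol ring expansion of 2-(1-hydroxycycloalkyl)dihydrofurans; running both in one flask on an alkynediol is the new part. C10 migrates with retention, so C4, C5, C6, C10 and C13 are untouched. The new centre C9 is controlled by the C8 carbinol (alkyne on the α face) and by the expected transition state in which the ring oxygen sits over the five-membered ring, anti to the carbinol oxygen, and the larger C11 methylene points outwards; this places O on the α face and C11 on the β face. The step needs migration of C10 and not of C7, which the quaternary carbon secures against a plain methylene. It also needs O-cyclisation before Meyer–Schuster ionisation of the propargylic alcohol, which the C13 hydroxyl held five atoms from C9 should secure.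

Step 17
Reactants: 23 spiro ketone (ring B formed)
Product: 24 8(17)-methylene compound
Conditions: Zn, CH2Br2, TiCl4, THF/CH2Cl2, 0 → 25 °C
Reagents that add atoms: dibromomethane, BrCBr
Why: Takai–Lombardo methylenation, a non-basic titanium carbenoid that converts hindered enolisable ketones without β-elimination of the C6 silyloxy group and leaves the lactone alone.

Step 18
Reactants: 24 8(17)-methylene compound
Product: 25 C16 primary alcohol
Conditions: DDQ, CH2Cl2/pH 7 buffer, 0 °C
Reagents that add atoms: none
Why: oxidative cleavage of the 4-methoxybenzyl ether by hydride abstraction and hydrolysis of the oxocarbenium ion; silyl ethers, alkene and lactone are inert.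

Step 19
Reactants: 25 C16 primary alcohol
Product: 26 C16 carboxylic acid
Conditions: TEMPO (20 mol %), PhI(OAc)2 (2.5 equiv), MeCN/H2O, 25 °C
Reagents that add atoms: water, O
Why: oxoammonium-mediated oxidation of the primary alcohol through the aldehyde hydrate to the acid; the tertiary ether and the alkene are not oxidised.

Step 20
Reactants: 26 C16 carboxylic acid
Product: 28 8(17)-ene hydroxy dilactone, via dihydroxy acid 27 (not isolated)
Conditions: HF·pyridine, THF/pyridine, 0 → 25 °C
Reagents that add atoms: none
Why: fluoride cleavage of both silyl ethers, after which the freed C15 hydroxyl closes the γ-lactone onto the C16 acid (5-exo-trig acyl substitution); the 6β-hydroxyl is anti to C19 across C5 and cannot translactonise.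

Step 21
Reactants: 28 8(17)-ene hydroxy dilactone
Product: 29 target
Conditions: [Ir(cod)(PCy3)(py)]PF6 (10 mol %), H2 (1 atm), CH2Cl2, 25 °C
Reagents that add atoms: none
Why: hydroxyl-directed hydrogenation: the 6β-hydroxyl binds the cationic iridium catalyst and hydrogen is delivered to the β face of the exocyclic alkene, the α face being shielded by the axial C1 methylene, so the C17 methyl ends α (sets C8).

**Compound list**
1 | (R)-4-[(tert-butyldimethylsilyl)oxy]cyclopent-2-en-1-one | O=C1C=C[C@H](O[Si](C)(C)C(C)(C)C)C1 | starting material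
2 | (R)-4-[(tert-butyldimethylsilyl)oxy]-2-iodocyclopent-2-en-1-one | O=C1C(I)=C[C@H](O[Si](C)(C)C(C)(C)C)C1 | intermediate
3 | allyl chloride (3-chloroprop-1-ene) | C=CCCl | starting material
4 | 9-borabicyclo[3.3.1]nonane | B1C2CCCC1CCC2 | starting material
5 | 9-(3-chloropropyl)-9-borabicyclo[3.3.1]nonane | ClCCCB1C2CCCC1CCC2 | intermediate
6 | (R)-4-[(tert-butyldimethylsilyl)oxy]-2-(3-chloropropyl)cyclopent-2-en-1-one | O=C1C(CCCCl)=C[C@H](O[Si](C)(C)C(C)(C)C)C1 | intermediate
7 | 1-methoxy-1-(trimethylsilyloxy)prop-1-ene (ketene silyl acetal of methyl propanoate, E/Z mixture) | CC=C(OC)O[Si](C)(C)C | starting material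
8 | methyl 2-[5-(tert-butyldimethylsilyloxy)-2-(3-chloropropyl)-3-(trimethylsilyloxy)cyclopent-2-en-1-yl]propanoate, ring substituents at C5 and C6 trans (H5 β, OTBS β), mixture at C4 | C[Si](C)(C)OC1=C(CCCCl)[C@@H](C(C)C(=O)OC)[C@H](O[Si](C)(C)C(C)(C)C)C1 | intermediate
9 | methyl 2-[5-(tert-butyldimethylsilyloxy)-2-(3-chloropropyl)-2-(hydroxymethyl)-3-oxocyclopentyl]propanoate, CH2OH (C20) on C10 cis to H5 and to OTBS and trans to the propanoate chain, mixture at C4 | O=C1C[C@@H](O[Si](C)(C)C(C)(C)C)[C@H](C(C)C(=O)OC)[C@]1(CO)CCCCl | intermediate (not isolated)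
10 | trans-fused keto δ-lactone: 7a-(3-chloropropyl)-5-(tert-butyldimethylsilyloxy)-4-methylhexahydrocyclopenta[c]pyran-3,7-dione, H-4a and OTBS β, chloropropyl α, mixture at C4 | O=C1C[C@@H](O[Si](C)(C)C(C)(C)C)[C@@H]2C(C)C(=O)OC[C@@]12CCCCl | intermediate
11 | enol triflate of 10 (C7=C8, OTf on C8), otherwise as 10 | FC(F)(F)S(=O)(=O)OC1=C[C@@H](O[Si](C)(C)C(C)(C)C)[C@@H]2C(C)C(=O)OC[C@@]12CCCCl | intermediate
12 | 3-iodopropyl analogue of 11 | FC(F)(F)S(=O)(=O)OC1=C[C@@H](O[Si](C)(C)C(C)(C)C)[C@@H]2C(C)C(=O)OC[C@@]12CCCI | intermediate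
13 | tricyclic enol triflate: ring A and the 19,20-δ-lactone form a 2-oxabicyclo[3.3.1]nonan-3-one (C18 methyl exo on C4) fused across C5–C10 to a cyclopentene with OTf on C8 (C7=C8) and 6β-OTBS; H5 β, C20 β | FC(F)(F)S(=O)(=O)OC1=C[C@@H](O[Si](C)(C)C(C)(C)C)[C@H]2[C@]13CCC[C@]2(C)C(=O)OC3 | intermediate
14 | 4-[(tert-butyldimethylsilyl)oxy]butanal | O=CCCCO[Si](C)(C)C(C)(C)C | starting material
15 | 4-[(tert-butyldimethylsilyl)oxy]-2-methylidenebutanal | C=C(C=O)CCO[Si](C)(C)C(C)(C)C | intermediate
16 | 2-{2-[(tert-butyldimethylsilyl)oxy]ethyl}prop-2-en-1-ol | C=C(CO)CCO[Si](C)(C)C(C)(C)C | intermediate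
17 | [(R)-2-{2-[(tert-butyldimethylsilyl)oxy]ethyl}oxiran-2-yl]methanol | C1O[C@@]1(CO)CCO[Si](C)(C)C(C)(C)C | intermediate
18 | (S)-2-{2-[(tert-butyldimethylsilyl)oxy]ethyl}-2-{[(4-methoxybenzyl)oxy]methyl}oxirane | C1O[C@@]1(COCc2ccc(OC)cc2)CCO[Si](C)(C)C(C)(C)C | intermediate
19 | (R)-1-[(tert-butyldimethylsilyl)oxy]-3-{[(4-methoxybenzyl)oxy]methyl}hex-5-yn-3-ol | C#CC[C@](O)(COCc1ccc(OC)cc1)CCO[Si](C)(C)C(C)(C)C | intermediate
20 | tricyclic enyne: 13 with the OTf on C8 replaced by the C9≡C11–C12H2–C13(OH)(CH2OPMB)(CH2CH2OTBS) chain, 13R | C1(C#CC[C@](O)(COCc2ccc(OC)cc2)CCO[Si](C)(C)C(C)(C)C)=C[C@@H](O[Si](C)(C)C(C)(C)C)[C@H]2[C@]13CCC[C@]2(C)C(=O)OC3 | intermediate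
21 | tricyclic alkynediol: cyclopentanol with 8β-OH and the alkynyl chain 8α, 6β-OTBS, H5 β, 19,20-lactone, 13R | O[C@@]1(C#CC[C@](O)(COCc2ccc(OC)cc2)CCO[Si](C)(C)C(C)(C)C)C[C@@H](O[Si](C)(C)C(C)(C)C)[C@H]2[C@]13CCC[C@]2(C)C(=O)OC3 | intermediate
22 | dihydrofuranyl carbinol: 21 after addition of the C13 oxygen to C9 (4,5-dihydrofuran, C9=C11) | O[C@@]1(C2=CC[C@](COCc3ccc(OC)cc3)(CCO[Si](C)(C)C(C)(C)C)O2)C[C@@H](O[Si](C)(C)C(C)(C)C)[C@H]2[C@]13CCC[C@]2(C)C(=O)OC3 | intermediate (not isolated)
23 | spiro ketone: 6β-(tert-butyldimethylsilyloxy)-8-oxo-9α,13-epoxy-17-nor-5β-labdan-19,20-olide with CH2OPMB (C16) and CH2CH2OTBS (C14–C15) on C13, 13R | O=C1C[C@@H](O[Si](C)(C)C(C)(C)C)[C@H]2[C@]3(CCC[C@]2(C)C(=O)OC3)[C@@]12CC[C@](COCc1ccc(OC)cc1)(CCO[Si](C)(C)C(C)(C)C)O2 | intermediate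
24 | 8(17)-methylene analogue of 23 | C=C1C[C@@H](O[Si](C)(C)C(C)(C)C)[C@H]2[C@]3(CCC[C@]2(C)C(=O)OC3)[C@@]12CC[C@](COCc1ccc(OC)cc1)(CCO[Si](C)(C)C(C)(C)C)O2 | intermediate
25 | 24 with free C16 hydroxyl (CH2OH on C13) | C=C1C[C@@H](O[Si](C)(C)C(C)(C)C)[C@H]2[C@]3(CCC[C@]2(C)C(=O)OC3)[C@@]12CC[C@](CO)(CCO[Si](C)(C)C(C)(C)C)O2 | intermediate
26 | C16 carboxylic acid (CO2H on C13), both silyl ethers in place | C=C1C[C@@H](O[Si](C)(C)C(C)(C)C)[C@H]2[C@]3(CCC[C@]2(C)C(=O)OC3)[C@@]12CC[C@](C(=O)O)(CCO[Si](C)(C)C(C)(C)C)O2 | intermediate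
27 | 6β,15-dihydroxy C16 acid | C=C1C[C@@H](O)[C@H]2[C@]3(CCC[C@]2(C)C(=O)OC3)[C@@]12CC[C@](C(=O)O)(CCO)O2 | intermediate (not isolated)
28 | 6β-hydroxy-9α,13-epoxy-5β-labd-8(17)-ene-19,20:16,15-diolide, 13R | C=C1C[C@@H](O)[C@H]2[C@]3(CCC[C@]2(C)C(=O)OC3)[C@@]12CC[C@]1(CCOC1=O)O2 | intermediate
29 | 6β-hydroxy-9α,13-epoxy-5β,8βH-labdane-19,20:16,15-diolide, 13R (CNP0393616.2) | C[C@@H]1C[C@@H](O)[C@H]2[C@]3(CCC[C@]2(C)C(=O)OC3)[C@@]12CC[C@]1(CCOC1=O)O2 | target

Total step count: 21. Longest linear sequence: 15 steps (from 1 through steps 1, 3–8 and 14–21).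

**Steps most likely to fail**

Step 16 (carries the label). The gold or the acid may ionise or transpose the tertiary propargylic hydroxyl (Meyer–Schuster pathway) before the C13 hydroxyl has added, or the shift may pass through the other rotamer of the oxocarbenium ion and put the ring oxygen on the β face. The fallback separates the two events and uses only known reactions. It sets out from 21: acid-free cycloisomerisation with PdCl2(MeCN)2 (5 mol %) in THF gives the dihydrofuran 22, which is isolated. The halonium-induced ring expansion of dihydrofuranyl carbinols (N-bromosuccinimide, propylene oxide, i-PrOH, −78 °C) then gives the 11-bromo spiro ketone F1, the oxocarbenium ion being formed irreversibly at low temperature without strong acid. Radical debromination with Bu3SnH/Et3B (toluene, 0 °C) brings the route back at 23.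

Step 15. Capture of O2 at the allenyl terminus (C11) instead of C8, attack from the α face, or reduction of the radical to the saturated hydrocarbon would all lose the 8β-carbinol. The fallback sets out from 20 and replaces the radical hydration by an ionic one: N-bromosuccinimide in aqueous acetone (0 °C) should give the bromohydrin F2, with bromine on C7 and water adding to the tertiary propargylic C8 from the open β face. Bu3SnH/Et3B (toluene, 0 °C) then removes the bromine and the route is rejoined at 21.

Step 21. Delivery of hydrogen through the homoallylic 6β-hydroxyl may be too weak and hydrogen may then enter from the wrong face or the alkene may isomerise without reduction. The fallback sets out from 28: RhCl3·3H2O (EtOH, 70 °C) moves the exocyclic double bond into the ring to give the Δ7 allylic alcohol F3. Its hydrogenation with [Ir(cod)(PCy3)(py)]PF6 and H2 is then directed by an allylic hydroxyl, the most dependable case of this catalyst, and should deliver hydrogen to the β face of C7 and C8 to arrive at 29.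

Further compounds
F1 | step 16 | 11-bromo spiro ketone (23 with Br on C11, mixture at C11) | O=C1C[C@@H](O[Si](C)(C)C(C)(C)C)[C@H]2[C@]3(CCC[C@]2(C)C(=O)OC3)[C@@]12C(Br)C[C@](COCc1ccc(OC)cc1)(CCO[Si](C)(C)C(C)(C)C)O2
F2 | step 15 | bromohydrin (21 with Br on C7, mixture at C7) | O[C@@]1(C#CC[C@](O)(COCc2ccc(OC)cc2)CCO[Si](C)(C)C(C)(C)C)C(Br)[C@@H](O[Si](C)(C)C(C)(C)C)[C@H]2[C@]13CCC[C@]2(C)C(=O)OC3
F3 | step 21 | 6β-hydroxy-9α,13-epoxy-5β-labd-7-ene-19,20:16,15-diolide, 13R | CC1=C[C@@H](O)[C@H]2[C@]3(CCC[C@]2(C)C(=O)OC3)[C@@]12CC[C@]1(CCOC1=O)O2
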